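## Analysis of the target

Target 24 is an unbranched chain of seven benzene rings joined by six diaryl ether oxygens and carrying eighteen free phenolic hydroxyls (C42H30O24). The rings are lettered A (the 2,4,6-trihydroxyphenoxy end) to G (the 3,4,5-trihydroxyphenyl end). In rings B, D and F, position 1 is bound to the oxygen shared with the preceding ring, position 4 to the oxygen shared with the following ring, and positions 3 and 5 carry hydroxyls. In rings C and E, position 1 is bound to the oxygen coming from ring B (or D), position 2 to the oxygen leading to ring D (or F), positions 3, 4 and 5 carry hydroxyls, and position 6 is the only CH. There is no stereocentre and no hindered axis, so the problem is one of regiochemistry and functional-group handling only. The hydroxyl arrays (pyrogallol units in rings C, E and G) are readily oxidised by air, above all as phenoxides, so the hydroxyls must stay masked until an acidic last step. The synthesis is hard because each ether oxygen sits, on one of its two carbons (A1, B4, C2, D4, E2, F4), between two oxygenated ortho positions, and because rings C and E are pentaoxygenated with two different aryl ethers on neighbouring carbons. The strategy rests on ring C and, identically, ring E: the para oxygens at C2 and C5 enclose the vicinal oxygens at C3 and C4, which is the pattern of a hydroquinone grown from squarate 6, while C1 with its ring B ether and C6 with its hydrogen correspond to a 1-aryloxyvinyl group. Since B–C and D–E are the same two-ring motif, one building block (12) serves twice.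

## Retrosynthetic reasoning

**24 from 23.** The last disconnection cuts eighteen O–alkyl bonds (twelve O–methyl, six O–isopropyl) and no skeletal bond. Alkyl ethers are the only permanent protection because they tolerate the organolithium, the thermolysis and the copper and palladium couplings. One Lewis-acid dealkylation under acidic, air-free conditions removes them all and leaves the diaryl ethers intact.

**23 from 21 and 22.** The A–B ether is cut between its oxygen and B1. The oxygen belongs to phenol 22, whose two ortho methoxy groups make it a poor partner for anything but a catalysed arylation, whereas B1 is flanked by hydrogens and is an accessible electrophile. B1 already carries an oxygen, so the electrophile is triflate 21, obtained from silyl ether 19 through phenol 20. The forward reaction is a palladium-catalysed etherification of an aryl triflate by a doubly ortho-substituted phenol.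

**19 from 12 and 18.** The C2–O–D1 ether is cut on the D1 side by the same logic: the crowded oxygen stays on ring C as the free phenol of 12, and D1, flanked by hydrogens, is the carbon of triflate 18. Triflate 18 comes from silyl ether 16 through phenol 17. This joins a two-ring and a four-ring piece late and convergently.

**16 from 12 and 15.** The E2–O–F1 ether is cut on the F1 side. The nucleophile is again phenol 12, now supplying rings D and E, and the electrophile is bromide 15, whose bromine sits between two hydrogens. Using 12 for both the B–C and the D–E pair halves the number of different intermediates.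

**15 from 13 and 14.** The F4–O–G1 ether is cut on the G1 side. The flanked oxygen stays on phenol 13 and the unhindered aryl group comes from boronic acid 14. An oxidative copper coupling is chosen because it leaves the bromide of 13 untouched, so the handle for the next coupling is in place from the start.

**12 from 11.** The isopropyl group on the C5 oxygen is removed to reveal hydroquinone 11. The forward alkylation must distinguish the C5 hydroxyl (one ortho hydrogen) from the C2 hydroxyl (buried between the aryloxy group and an isopropoxy group), and a secondary alkyl halide is chosen to make the most of that difference.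

**11 from 8 (key disconnection).** Ring C is opened at the C5–C6 bond and the bond between C2 and C5 is restored, which turns the benzene ring into the four-membered ring of cyclobutenone 8. This is done here, and not at a ring C oxygen, because it places all five oxygens by connectivity alone. The forward reaction is a thermal cascade through ketene 9 and dienone 10.

**8 from 5 and 6.** The C1–C2 bond is cut. C2 is a carbonyl carbon of squarate 6 and C1 is the oxygen-bearing carbon of vinyl ether 5, used as its lithio derivative 7.

**5 from 3 and 4; 3 from 2; 2 from 1.** The B4–O–C1 ether, the most crowded of the six, is not made by arylation at all: the flanked phenol oxygen of 3 is vinylated with 4 and ring C is then built on that vinyl group. Phenol 3 follows from hydroquinone 2 by silylation of its open hydroxyl, and 2 from quinone 1 by reduction.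

## Alternatives that were turned down

**Alternative 1:** The disconnection makes every aryl–O–aryl bond by nucleophilic aromatic substitution of a fluoride. The twelve hydroxyls that stand ortho to ether oxygens on rings A to F are carried as formyl groups, which activate each substitution, and the assembly ends at the hexabenzyl dodecaaldehyde A2. The forward key step is a twelvefold Baeyer–Villiger (Dakin-type) oxidation of A2 with excess peracid, giving the hexabenzyl dodecaformate A1 without closing any ring; formate solvolysis and hydrogenolysis would finish.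

- For it: the couplings need no metal and are activated exactly at the crowded positions. The final hydrogenolysis is milder than an eighteen-fold Lewis-acid dealkylation, and on both points this alternative is stronger than the chosen route.
- Against it: twelve oxidations on one molecule must each go by aryl migration and to completion, and a formyl group that takes the hydride-migration branch becomes a carboxylic acid and cannot be recovered. The rings grow more electron-rich as the reaction proceeds and are exposed to the oxidant. The fluorinated dialdehyde building blocks for seven different rings each need their own synthesis.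
- Comparison: the chosen route also ends in a many-fold reaction, but ether cleavage has no competing pathway and stalled material can be re-subjected. In exchange for metal-free couplings it offers rings C and E with all five oxygens fixed by construction, from building blocks that can be bought.

**Alternative 2:** The disconnection cuts the flanked F4–O–G1 ether and re-forms it inside a ring. Rings F and G are first joined as the ester A4, a brominated pyrogallol acylated on an outer hydroxyl by a fluorinated trimethoxybenzoyl group. In the forward key step the central phenoxide of A4 displaces the fluoride ortho to the ester carbonyl and closes the seven-membered ring of depsidone A3; the tether is later removed by lactone opening and decarboxylation.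

- For it: the intramolecular, carbonyl-activated substitution is a dependable way to make a diaryl ether at an oxygen between two substituents. For the F–G bond it is at least as secure as the oxidative copper coupling of step 7.
- Against it: it solves one of six ether bonds at the cost of esterification, lactone opening and decarboxylation. Applied to the B–C and D–E junctions, the acid partner would have to be a pentaoxygenated benzoic acid that is itself the unsolved problem.
- Comparison: the chosen strategy pays one less certain step for the F–G bond, but it removes the two hardest junctions (B4–O–C1 and D4–O–E1) from the list of arylations and builds rings C and E in the same stroke, in far fewer steps per ring.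

**Alternative 3:** The disconnection cuts both ether bonds of ring D at once. Ring D enters as a dichlorodimethoxybenzene bound to a cyclopentadienylruthenium cation, A6, and is attacked in one pot by two trimeric phenols, the A–B–C phenol A7 and the E–F–G phenol A8. In the forward key step the phenoxide of A7 displaces the chloride flanked by hydrogens, the phenoxide of A8 then displaces the chloride flanked by methoxy groups, and irradiation in a nitrile solvent releases the octadeca-O-methyl heptamer A5; no ring closes.

- For it: this is the most convergent endgame of all. Two halves are united in one flask without triflate intermediates, and on this point it is clearly stronger than the chosen route, which needs steps 9 to 11.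
- Against it: the second substitution must occur at a carbon between two methoxy groups with a nucleophile that carries an ortho aryloxy group, on an arene made less electrophilic by the first substitution. The ordering of the two substitutions rests only on a rate difference. Ruthenium is used stoichiometrically, and A7 and A8, which contain all the other crowded ethers and both pentaoxygenated rings, are left unsolved.
- Comparison: the chosen strategy offers a defined way to make exactly those rings and ethers, and a single intermediate (12) that provides four of the seven rings.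

Key step: step 5

Assumption: 13, 14 and 22 are taken as purchasable, and 12 is prepared once on a scale that serves both step 8 and step 11.

## Route

Step 1
Reactants: 1 2,6-dimethoxy-1,4-benzoquinone
Product: 2 2,6-dimethoxybenzene-1,4-diol
Conditions: Na2S2O4, EtOAc/H2O, rt, Ar
Reagents that add atoms: none
Why: Two-electron reduction of a quinone to its hydroquinone by dithionite; the air-sensitive product is carried on at once.

Step 2
Reactants: 2 2,6-dimethoxybenzene-1,4-diol
Product: 3 2,6-dimethoxy-4-(triisopropylsilyloxy)phenol
Conditions: TIPSCl (1.05 equiv), imidazole, DMF, 0 °C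
Reagents that add atoms: chlorotriisopropylsilane, CC(C)[Si](Cl)(C(C)C)C(C)C
Why: Silylation of a phenol with a bulky silyl chloride; the hydroxyl with two ortho hydrogens should react far faster than the one buried between two methoxy groups, so the open oxygen is capped and the flanked one stays free.

Step 3
Reactants: 3 2,6-dimethoxy-4-(triisopropylsilyloxy)phenol; 4 vinyl acetate
Product: 5 triisopropyl[3,5-dimethoxy-4-(vinyloxy)phenoxy]silane
Conditions: [Ir(cod)Cl]2 (2 mol%), Na2CO3 (0.6 equiv), toluene, 100 °C
Reagents that add atoms: none
Why: Iridium-catalysed transfer vinylation of a phenol by a vinyl ester (addition of the iridium phenoxide across the vinyl group, then loss of acetate); the small vinyl group is accepted by a doubly ortho-substituted phenol and the aryl silyl ether is inert to carbonate in toluene.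

Step 4
Reactants: 5 triisopropyl[3,5-dimethoxy-4-(vinyloxy)phenoxy]silane; 6 diisopropyl squarate
Product: 8 (±)-4-hydroxy-2,3-diisopropoxy-4-{1-[2,6-dimethoxy-4-(triisopropylsilyloxy)phenoxy]vinyl}cyclobut-2-en-1-one, via aryloxyvinyllithium 7 (not isolated)
Conditions: t-BuLi (1.1 equiv), THF, −78 °C; then cannulated into 6, THF, −78 °C; aq. NH4Cl, −78 °C
Reagents that add atoms: none
Why: Alpha-lithiation of a vinyl ether at the sp2 C–H next to oxygen, then 1,2-addition of the vinyllithium to one carbonyl of the squarate ester, the standard entry to 4-substituted 4-hydroxycyclobutenones. The ether oxygen of 5 has no ortho hydrogen and the bulky silyl ether shields the remaining ring hydrogens, so deprotonation should occur at the vinyl group. The carbinol carbon is formed racemic and is destroyed in step 5.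

Step 5
Reactants: 8 (±)-4-hydroxy-2,3-diisopropoxy-4-{1-[2,6-dimethoxy-4-(triisopropylsilyloxy)phenoxy]vinyl}cyclobut-2-en-1-one
Product: 11 5-[2,6-dimethoxy-4-(triisopropylsilyloxy)phenoxy]-2,3-diisopropoxybenzene-1,4-diol (ring B-ring C hydroquinone), via dienylketene 9 (not isolated), via cyclohexadienone 10 (not isolated)
Conditions: toluene (degassed), 110 °C, Ar
Reagents that add atoms: none
Why: Heating opens the cyclobutenone by a thermal conrotatory 4-pi ring opening that breaks the bond between the carbinol and carbonyl carbons and gives dienylketene 9. The ketene carbon then bonds to the vinyl CH2 in a disrotatory 6-pi electrocyclisation, a six-membered closure that forms the C5–C6 bond of ring C and gives dienone 10, which enolises to the aromatic hydroquinone 11. The closest known reaction type is the thermal ring expansion of 4-alkenyl-4-hydroxycyclobutenones derived from squarate esters, which includes adducts of alpha-lithiated enol ethers. No stereocentre is created and the carbinol centre of 8 disappears. The selectivity needed is torquoselectivity: the hydroxyl must rotate outward so that the aryloxyvinyl group ends cis to the ketene, and as the donor substituent on the breaking bond the hydroxyl is the group that prefers outward rotation. Regiochemistry needs no control, because the connectivity of 8 fixes every oxygen: the alkene carbons of the squarate become C3 and C4 with their isopropoxy groups, the carbonyl and carbinol carbons become C5 and C2, and the vinyl ether supplies C1 with the ring B ether and C6 with its hydrogen. Air is excluded because 11 is an electron-rich hydroquinone that would otherwise go on to the quinone.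

Step 6
Reactants: 11 5-[2,6-dimethoxy-4-(triisopropylsilyloxy)phenoxy]-2,3-diisopropoxybenzene-1,4-diol
Product: 12 6-[2,6-dimethoxy-4-(triisopropylsilyloxy)phenoxy]-2,3,4-triisopropoxyphenol
Conditions: 2-bromopropane (1.1 equiv), K2CO3 (1.1 equiv), DMF (degassed), 40 °C, Ar
Reagents that add atoms: 2-bromopropane, CC(C)Br
Why: Williamson etherification with a secondary halide, whose SN2 transition state is sensitive to crowding; the C5 phenoxide has one ortho hydrogen whereas the C2 phenoxide lies between the diaryl ether and an isopropoxy group, so the C5 oxygen should be alkylated and the C2 hydroxyl left free.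

Step 7
Reactants: 13 4-bromo-2,6-dimethoxyphenol; 14 (3,4,5-trimethoxyphenyl)boronic acid
Product: 15 5-(4-bromo-2,6-dimethoxyphenoxy)-1,2,3-trimethoxybenzene (ring F-ring G bromide)
Conditions: Cu(OAc)2, pyridine, 4 Å MS, CH2Cl2, air, rt
Reagents that add atoms: none
Why: Chan–Lam oxidative O-arylation of a phenol by an arylboronic acid, which accepts 2,6-disubstituted phenols and electron-rich boronic acids and leaves an aryl bromide untouched at room temperature. The bromine also blocks the para position at which such phenols otherwise dimerise oxidatively.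

Step 8
Reactants: 12 6-[2,6-dimethoxy-4-(triisopropylsilyloxy)phenoxy]-2,3,4-triisopropoxyphenol; 15 5-(4-bromo-2,6-dimethoxyphenoxy)-1,2,3-trimethoxybenzene
Product: 16 D-E-F-G tetramer triisopropylsilyl ether (12 O-arylated on its free phenol by the 3,5-dimethoxy-4-(3,4,5-trimethoxyphenoxy)phenyl group of 15)
Conditions: CuI (20 mol%), N,N-dimethylglycine hydrochloride (60 mol%), Cs2CO3, 1,4-dioxane, 100 °C, Ar
Reagents that add atoms: none
Why: Ligand-accelerated Ullmann diaryl ether coupling; the bromide carbon is flanked by two hydrogens and the only free hydroxyl is the crowded one of 12, so only the rate, not the site, is in question. Dry carbonate in dioxane is chosen to keep the aryl silyl ether intact.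

Step 9
Reactants: 16 D-E-F-G tetramer triisopropylsilyl ether
Product: 17 D-E-F-G tetramer phenol (free hydroxyl at D1)
Conditions: Bu4NF, AcOH (1:1), THF, 0 °C
Reagents that add atoms: none
Why: Fluoride cleavage of an aryl silyl ether; the acetic acid buffer keeps the electron-rich phenol protonated and limits oxidation.

Step 10
Reactants: 17 D-E-F-G tetramer phenol
Product: 18 D-E-F-G tetramer triflate (trifluoromethanesulfonate at D1)
Conditions: Tf2O, pyridine, CH2Cl2, −20 to 0 °C
Reagents that add atoms: trifluoromethanesulfonic anhydride, O=S(=O)(OS(=O)(=O)C(F)(F)F)C(F)(F)F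
Why: Standard sulfonylation of an unhindered phenol; all other oxygens are ethers.

Step 11
Reactants: 12 6-[2,6-dimethoxy-4-(triisopropylsilyloxy)phenoxy]-2,3,4-triisopropoxyphenol; 18 D-E-F-G tetramer triflate
Product: 19 B-C-D-E-F-G hexamer triisopropylsilyl ether (silyl ether at B1)
Conditions: Pd(OAc)2 (5 mol%), 2-di-tert-butylphosphino-2',4',6'-triisopropylbiphenyl (10 mol%), K3PO4, toluene, 100 °C, Ar
Reagents that add atoms: none
Why: Buchwald–Hartwig-type palladium-catalysed diaryl ether formation from an aryl triflate and a phenol; the bulky di-tert-butyl biaryl phosphine drives C–O reductive elimination, which is helped by an ortho-substituted, electron-rich phenoxide, and the triflate carbon has two ortho hydrogens. K3PO4 in toluene does not touch the silyl ether.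

Step 12
Reactants: 19 B-C-D-E-F-G hexamer triisopropylsilyl ether
Product: 20 B-C-D-E-F-G hexamer phenol (free hydroxyl at B1)
Conditions: Bu4NF, AcOH (1:1), THF, 0 °C
Reagents that add atoms: none
Why: Buffered fluoride desilylation as in step 9; the molecule contains no other silyl group.

Step 13
Reactants: 20 B-C-D-E-F-G hexamer phenol
Product: 21 B-C-D-E-F-G hexamer triflate (trifluoromethanesulfonate at B1)
Conditions: Tf2O, pyridine, CH2Cl2, −20 to 0 °C
Reagents that add atoms: trifluoromethanesulfonic anhydride, O=S(=O)(OS(=O)(=O)C(F)(F)F)C(F)(F)F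
Why: Triflation of the single free, unhindered phenol as in step 10.

Step 14
Reactants: 21 B-C-D-E-F-G hexamer triflate; 22 2,4,6-trimethoxyphenol
Product: 23 dodeca-O-methyl hexa-O-isopropyl heptamer (rings A to G complete)
Conditions: Pd(OAc)2 (5 mol%), 2-di-tert-butylphosphino-2',4',6'-triisopropylbiphenyl (10 mol%), K3PO4, toluene (degassed), 100 °C, Ar
Reagents that add atoms: none
Why: The same palladium-catalysed etherification of an aryl triflate as in step 11, now with a small, electron-rich 2,6-disubstituted phenol as nucleophile and a triflate carbon flanked by hydrogens.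

Step 15
Reactants: 23 dodeca-O-methyl hexa-O-isopropyl heptamer
Product: 24 CNP0292517.0
Conditions: BBr3 (large excess), CH2Cl2, −78 °C to rt, Ar; H2O, 0 °C; degassed work-up
Reagents that add atoms: none
Why: Lewis-acid cleavage of aryl alkyl ethers (bromide attacks the alkyl carbon of the boron-complexed ether); isopropyl ethers cleave faster than methyl ethers and diaryl ethers are inert because neither carbon can be attacked. The acidic, air-free conditions suit the polyphenol.

## Compound list

1 | 2,6-dimethoxy-1,4-benzoquinone | COC1=CC(=O)C=C(OC)C1=O | starting material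
2 | 2,6-dimethoxybenzene-1,4-diol | COc1cc(O)cc(OC)c1O | intermediate
3 | 2,6-dimethoxy-4-(triisopropylsilyloxy)phenol | COc1cc(O[Si](C(C)C)(C(C)C)C(C)C)cc(OC)c1O | intermediate
4 | vinyl acetate | CC(=O)OC=C | starting material
5 | triisopropyl[3,5-dimethoxy-4-(vinyloxy)phenoxy]silane | C=COc1c(OC)cc(O[Si](C(C)C)(C(C)C)C(C)C)cc1OC | intermediate
6 | diisopropyl squarate (3,4-diisopropoxycyclobut-3-ene-1,2-dione) | CC(C)OC1=C(OC(C)C)C(=O)C1=O | starting material
7 | {1-[2,6-dimethoxy-4-(triisopropylsilyloxy)phenoxy]vinyl}lithium | [Li]C(=C)Oc1c(OC)cc(O[Si](C(C)C)(C(C)C)C(C)C)cc1OC | intermediate (not isolated)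
8 | (±)-4-hydroxy-2,3-diisopropoxy-4-{1-[2,6-dimethoxy-4-(triisopropylsilyloxy)phenoxy]vinyl}cyclobut-2-en-1-one | CC(C)OC1=C(OC(C)C)C(O)(C(=C)Oc2c(OC)cc(O[Si](C(C)C)(C(C)C)C(C)C)cc2OC)C1=O | intermediate
9 | (3Z)-5-[2,6-dimethoxy-4-(triisopropylsilyloxy)phenoxy]-4-hydroxy-2,3-diisopropoxyhexa-1,3,5-trien-1-one (dienylketene) | CC(C)OC(=C=O)/C(OC(C)C)=C(/O)C(=C)Oc1c(OC)cc(O[Si](C(C)C)(C(C)C)C(C)C)cc1OC | intermediate (not isolated)
10 | 5-[2,6-dimethoxy-4-(triisopropylsilyloxy)phenoxy]-4-hydroxy-2,3-diisopropoxycyclohexa-2,4-dien-1-one | CC(C)OC1=C(OC(C)C)C(O)=C(Oc2c(OC)cc(O[Si](C(C)C)(C(C)C)C(C)C)cc2OC)CC1=O | intermediate (not isolated)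
11 | 5-[2,6-dimethoxy-4-(triisopropylsilyloxy)phenoxy]-2,3-diisopropoxybenzene-1,4-diol (free hydroxyls at C2 and C5 of the new ring) | CC(C)Oc1c(O)cc(Oc2c(OC)cc(O[Si](C(C)C)(C(C)C)C(C)C)cc2OC)c(O)c1OC(C)C | intermediate
12 | 6-[2,6-dimethoxy-4-(triisopropylsilyloxy)phenoxy]-2,3,4-triisopropoxyphenol | CC(C)Oc1cc(Oc2c(OC)cc(O[Si](C(C)C)(C(C)C)C(C)C)cc2OC)c(O)c(OC(C)C)c1OC(C)C | intermediate
13 | 4-bromo-2,6-dimethoxyphenol | COc1cc(Br)cc(OC)c1O | starting material
14 | (3,4,5-trimethoxyphenyl)boronic acid | COc1cc(B(O)O)cc(OC)c1OC | starting material
15 | 5-(4-bromo-2,6-dimethoxyphenoxy)-1,2,3-trimethoxybenzene | COc1cc(Oc2c(OC)cc(Br)cc2OC)cc(OC)c1OC | intermediate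
16 | D-E-F-G tetramer silyl ether (ring D 3,5-dimethoxy with OSi(i-Pr)3 at D1; ring E 3,4,5-triisopropoxy with CH at E6; ring F 3,5-dimethoxy; ring G 3,4,5-trimethoxyphenyl; ethers D4–O–E1, E2–O–F1, F4–O–G1) | CC(C)[Si](C(C)C)(C(C)C)Oc1cc(OC)c(Oc2cc(OC(C)C)c(OC(C)C)c(OC(C)C)c2Oc2cc(OC)c(Oc3cc(OC)c(OC)c(OC)c3)c(OC)c2)c(OC)c1 | intermediate
17 | D-E-F-G tetramer phenol (16 with free hydroxyl at D1) | Oc1cc(OC)c(Oc2cc(OC(C)C)c(OC(C)C)c(OC(C)C)c2Oc2cc(OC)c(Oc3cc(OC)c(OC)c(OC)c3)c(OC)c2)c(OC)c1 | intermediate
18 | D-E-F-G tetramer triflate (trifluoromethanesulfonate at D1) | O=S(=O)(Oc1cc(OC)c(Oc2cc(OC(C)C)c(OC(C)C)c(OC(C)C)c2Oc2cc(OC)c(Oc3cc(OC)c(OC)c(OC)c3)c(OC)c2)c(OC)c1)C(F)(F)F | intermediate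
19 | B-C-D-E-F-G hexamer silyl ether (ring B 3,5-dimethoxy with OSi(i-Pr)3 at B1; rings C and E 3,4,5-triisopropoxy; rings D and F 3,5-dimethoxy; ring G 3,4,5-trimethoxyphenyl) | CC(C)[Si](C(C)C)(C(C)C)Oc1cc(OC)c(Oc2cc(OC(C)C)c(OC(C)C)c(OC(C)C)c2Oc2cc(OC)c(Oc3cc(OC(C)C)c(OC(C)C)c(OC(C)C)c3Oc3cc(OC)c(Oc4cc(OC)c(OC)c(OC)c4)c(OC)c3)c(OC)c2)c(OC)c1 | intermediate
20 | B-C-D-E-F-G hexamer phenol (free hydroxyl at B1) | Oc1cc(OC)c(Oc2cc(OC(C)C)c(OC(C)C)c(OC(C)C)c2Oc2cc(OC)c(Oc3cc(OC(C)C)c(OC(C)C)c(OC(C)C)c3Oc3cc(OC)c(Oc4cc(OC)c(OC)c(OC)c4)c(OC)c3)c(OC)c2)c(OC)c1 | intermediate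
21 | B-C-D-E-F-G hexamer triflate (trifluoromethanesulfonate at B1) | O=S(=O)(Oc1cc(OC)c(Oc2cc(OC(C)C)c(OC(C)C)c(OC(C)C)c2Oc2cc(OC)c(Oc3cc(OC(C)C)c(OC(C)C)c(OC(C)C)c3Oc3cc(OC)c(Oc4cc(OC)c(OC)c(OC)c4)c(OC)c3)c(OC)c2)c(OC)c1)C(F)(F)F | intermediate
22 | 2,4,6-trimethoxyphenol | COc1cc(OC)c(O)c(OC)c1 | starting material
23 | dodeca-O-methyl hexa-O-isopropyl heptamer (24 with methyl ethers on rings A, B, D, F, G and isopropyl ethers on rings C and E) | COc1cc(OC)c(Oc2cc(OC)c(Oc3cc(OC(C)C)c(OC(C)C)c(OC(C)C)c3Oc3cc(OC)c(Oc4cc(OC(C)C)c(OC(C)C)c(OC(C)C)c4Oc4cc(OC)c(Oc5cc(OC)c(OC)c(OC)c5)c(OC)c4)c(OC)c3)c(OC)c2)c(OC)c1 | intermediate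
24 | CNP0292517.0 | Oc1cc(O)c(Oc2cc(O)c(Oc3cc(O)c(O)c(O)c3Oc3cc(O)c(Oc4cc(O)c(O)c(O)c4Oc4cc(O)c(Oc5cc(O)c(O)c(O)c5)c(O)c4)c(O)c3)c(O)c2)c(O)c1 | target

## Step count and risks

Total step count: 15. Longest linear sequence: 14 steps (steps 1 to 6, then 8 to 15); step 7 is a one-step branch.

**Step 5 (key step).** The ring opening may send the hydroxyl inward, or the bulky aryloxy group may disfavour the s-cis arrangement needed for the 6-pi closure. In either case the ketene would be captured by the tertiary hydroxyl as a lactone instead of closing ring C, and traces of air would carry the product on to the quinone. The fallback keeps ring C squarate-derived but makes the ring B ether by conjugate addition; it sets out from 6 and 3 and returns at 11. CH2=CHMgBr is added to 6 to give 4-hydroxy-2,3-diisopropoxy-4-vinylcyclobut-2-en-1-one F1, whose thermolysis (the parent case of this ring expansion) gives 2,3-diisopropoxybenzene-1,4-diol F2. Oxidation with Ag2O gives 2,3-diisopropoxy-1,4-benzoquinone F3. Base-mediated addition of phenol 3 to an excess of F3, which reoxidises the adduct, gives 5-[2,6-dimethoxy-4-(triisopropylsilyloxy)phenoxy]-2,3-diisopropoxy-1,4-benzoquinone F4, and reduction with Na2S2O4 gives 11.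

**Step 4.** Metalation may occur on the ring between the methoxy and silyloxy groups (followed by silyl migration), or the lithiated aryl vinyl ether may lose aryloxide by alpha-elimination before it meets the squarate. The fallback fixes the metalation site with a halogen; it sets out from 3 and returns at 7, and thence at 8. Phenol 3 is treated with KH and trichloroethylene to give (E)-1,2-dichlorovinyl 2,6-dimethoxy-4-(triisopropylsilyloxy)phenyl ether F5. n-BuLi (2.2 equiv, −78 to −40 °C) and a methanol quench give the ethynyl aryl ether F6. Markovnikov addition of HI (from Me3SiCl, NaI and one equivalent of water in MeCN, −20 °C) gives the 1-iodovinyl aryl ether F7, and iodine–lithium exchange with t-BuLi at −78 °C gives 7, which is added to 6 as in step 4.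

**Step 6.** The alkylation may lose site selectivity, with some reaction at the crowded C2 oxygen and some double alkylation, and the hydroquinone anion may be oxidised by adventitious air. The fallback differentiates the two oxygens before the ring exists; it sets out from 8 and returns at 12. The tertiary hydroxyl of 8 is converted with MOMCl and i-Pr2NEt into the methoxymethyl ether F8. Thermolysis as in step 5 gives 4-(methoxymethoxy)phenol F9, in which only the C5 hydroxyl is free. Isopropylation gives the fully protected ring B-ring C unit F10, and HCl in methanol removes the methoxymethyl group to give 12.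

**Step 11.** The phenoxide of 12 or the base may attack the triflate at sulfur and return phenol 17, or C–O reductive elimination may be too slow for so crowded a phenoxide, so that the triflate is consumed by reduction. The fallback inverts the polarity of ring D; it sets out from 18 and returns at 19. Miyaura borylation of 18 (B2pin2, Pd(dppf)Cl2, KOAc, dioxane, 80 °C) gives the D-E-F-G tetramer pinacol boronate F11, which is coupled with 12 under Chan–Lam conditions for boronic esters (Cu(OAc)2, boric acid, 4 Å MS, MeCN, 80 °C, air) to give 19.

**Step 14.** Phenol 22 may be oxidised under hot basic conditions, and the triflate of the large substrate may be cleaved before coupling. The fallback exchanges the roles of the partners and makes no new compound; it sets out from 20 and returns at 23. Phenol 20 is coupled with 2-iodo-1,3,5-trimethoxybenzene (COc1cc(OC)c(I)c(OC)c1) under Ullmann conditions for hindered partners (CuI, picolinic acid, K3PO4, DMSO, 90 °C), which also saves step 13.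

**Step 15.** Cleavage may stall at partly methylated stages as boron chelates precipitate, and the polyphenol may be oxidised during isolation. The fallback stages the cleavage and purifies through a stable derivative; it sets out from 23 and returns at 24. BCl3 (CH2Cl2, −78 to 0 °C) removes the six isopropyl groups to give the hexahydroxy dodeca-O-methyl heptamer F12, and BBr3 then cleaves the methyl ethers. The crude product is acetylated (Ac2O, pyridine) to the octadecaacetate F13, which can be chromatographed on silica, and degassed methanolic HCl releases 24.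

## Further compounds

F1 | step 5 | 4-hydroxy-2,3-diisopropoxy-4-vinylcyclobut-2-en-1-one | CC(C)OC1=C(OC(C)C)C(O)(C=C)C1=O
F2 | step 5 | 2,3-diisopropoxybenzene-1,4-diol | CC(C)Oc1c(O)ccc(O)c1OC(C)C
F3 | step 5 | 2,3-diisopropoxy-1,4-benzoquinone | CC(C)OC1=C(OC(C)C)C(=O)C=CC1=O
F4 | step 5 | 5-[2,6-dimethoxy-4-(triisopropylsilyloxy)phenoxy]-2,3-diisopropoxy-1,4-benzoquinone | CC(C)OC1=C(OC(C)C)C(=O)C(Oc2c(OC)cc(O[Si](C(C)C)(C(C)C)C(C)C)cc2OC)=CC1=O
F5 | step 4 | (E)-1,2-dichlorovinyl 2,6-dimethoxy-4-(triisopropylsilyloxy)phenyl ether | Cl/C=C(/Cl)Oc1c(OC)cc(O[Si](C(C)C)(C(C)C)C(C)C)cc1OC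
F6 | step 4 | ethynyl 2,6-dimethoxy-4-(triisopropylsilyloxy)phenyl ether | C#COc1c(OC)cc(O[Si](C(C)C)(C(C)C)C(C)C)cc1OC
F7 | step 4 | 1-iodovinyl 2,6-dimethoxy-4-(triisopropylsilyloxy)phenyl ether | C=C(I)Oc1c(OC)cc(O[Si](C(C)C)(C(C)C)C(C)C)cc1OC
F8 | step 6 | (±)-2,3-diisopropoxy-4-(methoxymethoxy)-4-{1-[2,6-dimethoxy-4-(triisopropylsilyloxy)phenoxy]vinyl}cyclobut-2-en-1-one | CC(C)OC1=C(OC(C)C)C(OCOC)(C(=C)Oc2c(OC)cc(O[Si](C(C)C)(C(C)C)C(C)C)cc2OC)C1=O
F9 | step 6 | 5-[2,6-dimethoxy-4-(triisopropylsilyloxy)phenoxy]-2,3-diisopropoxy-4-(methoxymethoxy)phenol | COCOc1c(Oc2c(OC)cc(O[Si](C(C)C)(C(C)C)C(C)C)cc2OC)cc(O)c(OC(C)C)c1OC(C)C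
F10 | step 6 | triisopropyl{3,5-dimethoxy-4-[3,4,5-triisopropoxy-2-(methoxymethoxy)phenoxy]phenoxy}silane | COCOc1c(Oc2c(OC)cc(O[Si](C(C)C)(C(C)C)C(C)C)cc2OC)cc(OC(C)C)c(OC(C)C)c1OC(C)C
F11 | step 11 | D-E-F-G tetramer pinacol boronate (18 with 4,4,5,5-tetramethyl-1,3,2-dioxaborolan-2-yl in place of the triflate at D1) | CC1(C)OB(OC1(C)C)c1cc(OC)c(Oc2cc(OC(C)C)c(OC(C)C)c(OC(C)C)c2Oc2cc(OC)c(Oc3cc(OC)c(OC)c(OC)c3)c(OC)c2)c(OC)c1
F0 | step 14 | none | none
F12 | step 15 | hexahydroxy dodeca-O-methyl heptamer (23 with free hydroxyls on rings C and E) | COc1cc(OC)c(Oc2cc(OC)c(Oc3cc(O)c(O)c(O)c3Oc3cc(OC)c(Oc4cc(O)c(O)c(O)c4Oc4cc(OC)c(Oc5cc(OC)c(OC)c(OC)c5)c(OC)c4)c(OC)c3)c(OC)c2)c(OC)c1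
F13 | step 15 | octadeca-O-acetate of 24 | CC(=O)Oc1cc(OC(C)=O)c(Oc2cc(OC(C)=O)c(Oc3cc(OC(C)=O)c(OC(C)=O)c(OC(C)=O)c3Oc3cc(OC(C)=O)c(Oc4cc(OC(C)=O)c(OC(C)=O)c(OC(C)=O)c4Oc4cc(OC(C)=O)c(Oc5cc(OC(C)=O)c(OC(C)=O)c(OC(C)=O)c5)c(OC(C)=O)c4)c(OC(C)=O)c3)c(OC(C)=O)c2)c(OC(C)=O)c1
A1 | alternative 1 | hexabenzyl dodecaformate heptamer | C(c9ccccc9)Oc1cc(OC=O)c(Oc2cc(OC=O)c(Oc3cc(OC=O)c(OCc8ccccc8)c(OC=O)c3Oc3cc(OC=O)c(Oc4cc(OC=O)c(OCc7ccccc7)c(OC=O)c4Oc4cc(OC=O)c(Oc5cc(OCc6ccccc6)c(OCc6ccccc6)c(OCc6ccccc6)c5)c(OC=O)c4)c(OC=O)c3)c(OC=O)c2)c(OC=O)c1
A2 | alternative 1 | hexabenzyl dodecaaldehyde heptamer | C(c9ccccc9)Oc1cc(C=O)c(Oc2cc(C=O)c(Oc3cc(C=O)c(OCc8ccccc8)c(C=O)c3Oc3cc(C=O)c(Oc4cc(C=O)c(OCc7ccccc7)c(C=O)c4Oc4cc(C=O)c(Oc5cc(OCc6ccccc6)c(OCc6ccccc6)c(OCc6ccccc6)c5)c(C=O)c4)c(C=O)c3)c(C=O)c2)c(C=O)c1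
A3 | alternative 2 | bromo hydroxy trimethoxy depsidone (dibenzo[b,e][1,4]dioxepin-11-one) | COc1cc2Oc3c(O)cc(Br)cc3OC(=O)c2c(OC)c1OC
A4 | alternative 2 | 5-bromo-2,3-dihydroxyphenyl 6-fluoro-2,3,4-trimethoxybenzoate | COc1cc(F)c(C(=O)Oc2cc(Br)cc(O)c2O)c(OC)c1OC
A5 | alternative 3 | octadeca-O-methyl heptamer | COc1cc(OC)c(Oc2cc(OC)c(Oc3cc(OC)c(OC)c(OC)c3Oc3cc(OC)c(Oc4cc(OC)c(OC)c(OC)c4Oc4cc(OC)c(Oc5cc(OC)c(OC)c(OC)c5)c(OC)c4)c(OC)c3)c(OC)c2)c(OC)c1
A6 | alternative 3 | (cyclopentadienyl)(2,5-dichloro-1,3-dimethoxybenzene)ruthenium hexafluorophosphate | COc1cc(Cl)cc(OC)c1Cl.[Ru+2].c1cc[cH-]c1.F[P-](F)(F)(F)(F)F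
A7 | alternative 3 | A-B-C trimer phenol (per-O-methyl, free hydroxyl at C2 of ring C) | COc1cc(OC)c(Oc2cc(OC)c(Oc3cc(OC)c(OC)c(OC)c3O)c(OC)c2)c(OC)c1
A8 | alternative 3 | E-F-G trimer phenol (per-O-methyl, free hydroxyl at E1 of ring E) | Oc1cc(OC)c(OC)c(OC)c1Oc1cc(OC)c(Oc2cc(OC)c(OC)c(OC)c2)c(OC)c1
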